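**Assumption:** the target has no stereocentre and no E/Z element (it is achiral), so "single enantiomer" needs no stereocontrol. As in-flask intermediates I number only discrete metal-free species (3 and 8), not catalyst-bound organometallics or statistical mixtures of partly protected or deprotected compounds.

## Retrosynthetic overview

1. Target 12 ⇐ tris-MOM flavone 11; the three B-ring phenols are unmasked last.
2. Key step: the pyranone ring is cut at C4–C3 and O1–C2 in one operation. A Rh-catalysed oxidative [4+2] annulation (aldehyde C–H activation) joins salicylaldehyde 5 with internal alkyne 10, which already carries the B ring and the C3 prenyl group. This avoids the 1,3-diketone / Baker–Venkataraman route and any late C3 prenylation.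
3. 5 ⇐ 2,4,6-trihydroxybenzaldehyde 1. The formyl group blocks C1, so bis-C-prenylation can only go to C3/C5; 4-O-methylation follows. Aldehyde 5 is C2-symmetric, so either OH gives the same chromone.
4. 10 ⇐ 2,4,5-trihydroxybenzaldehyde 6 by MOM protection, one-carbon homologation to the aryl alkyne, and Cu-catalysed alkynyl–prenyl coupling.
5. Ring order: the A and B rings are bought; the only ring built is the C ring (pyran-4-one), in step 6.

## Route

Step 1
Reactants: 1 2,4,6-trihydroxybenzaldehyde; 2 prenyl bromide (1-bromo-3-methylbut-2-ene)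
Product: 4 2,4,6-trihydroxy-3,5-bis(3-methylbut-2-en-1-yl)benzaldehyde, via 2,4,6-trihydroxy-3-(3-methylbut-2-en-1-yl)benzaldehyde 3 (not isolated)
Conditions: 2 (2.2 equiv), 10% aq KOH, 0 °C → rt; then dil. HCl to pH 3
Reagents that add atoms: none
Why: Phenoxide C-alkylation of a phloroglucinol-type ring in water, where the formyl group blocks C1 so only C3 and C5 can be prenylated and the second alkylation gives the symmetric product; no stereocentre is formed, and a modest yield with chromatographic removal of mono- and over-alkylated material is accepted at this cheap first step.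

Step 2
Reactants: 4 2,4,6-trihydroxy-3,5-bis(3-methylbut-2-en-1-yl)benzaldehyde
Product: 5 2,6-dihydroxy-4-methoxy-3,5-bis(3-methylbut-2-en-1-yl)benzaldehyde
Conditions: MeI (1.1 equiv), K2CO3 (1.05 equiv), acetone, rt
Reagents that add atoms: iodomethane, CI
Why: Chemoselective Williamson O-methylation, since the 4-OH para to the aldehyde is the most acidic phenol and the only one not hydrogen-bonded to C=O, so one equivalent of base and MeI methylates it and leaves the two chelated ortho-OH groups free; no stereocentre.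

Step 3
Reactants: 6 2,4,5-trihydroxybenzaldehyde
Product: 7 2,4,5-tris(methoxymethoxy)benzaldehyde
Conditions: NaH (3.5 equiv), MOMCl (3.5 equiv), DMF, 0 °C → rt, Ar
Reagents that add atoms: chloromethyl methyl ether (MOMCl), COCCl
Why: Williamson-type MOM protection of all three phenoxides (NaH is needed for the chelated 2-OH), giving acetals that tolerate the basic, copper and rhodium steps that follow; no stereocentre.

Step 4
Reactants: 7 2,4,5-tris(methoxymethoxy)benzaldehyde
Product: 9 1-ethynyl-2,4,5-tris(methoxymethoxy)benzene, via 1-(2-diazoethenyl)-2,4,5-tris(methoxymethoxy)benzene 8 (not isolated)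
Conditions: dimethyl (1-diazo-2-oxopropyl)phosphonate (1.5 equiv), K2CO3 (2 equiv), MeOH, 0 °C → rt
Reagents that add atoms: dimethyl (1-diazo-2-oxopropyl)phosphonate (Ohira–Bestmann reagent), CC(=O)C(=[N+]=[N-])P(=O)(OC)OC
Why: Ohira–Bestmann (Seyferth–Gilbert) homologation, in which methoxide unmasks the diazomethylphosphonate anion, Horner–Wadsworth–Emmons-type olefination gives diazoalkene 8, and loss of N2 with a 1,2-hydride shift gives the terminal alkyne while the MOM ethers are inert to K2CO3/MeOH; no stereocentre.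

Step 5
Reactants: 9 1-ethynyl-2,4,5-tris(methoxymethoxy)benzene; 2 prenyl bromide
Product: 10 1,2,4-tris(methoxymethoxy)-5-(5-methylhex-4-en-1-yn-1-yl)benzene
Conditions: 2 (1.3 equiv), CuI (10 mol %), K2CO3 (1.5 equiv), n-Bu4NI (10 mol %), DMF, rt, Ar
Reagents that add atoms: none
Why: Copper-catalysed alkynyl–allyl coupling, in which the catalytic copper(I) acetylide of 9 displaces bromide at the unhindered primary carbon of 2 (SN2 rather than SN2') to give the linear skipped enyne under a base mild enough to avoid alkyne–allene isomerisation; no stereocentre.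

Step 6
Reactants: 5 2,6-dihydroxy-4-methoxy-3,5-bis(3-methylbut-2-en-1-yl)benzaldehyde; 10 1,2,4-tris(methoxymethoxy)-5-(5-methylhex-4-en-1-yn-1-yl)benzene
Product: 11 5-hydroxy-7-methoxy-3,6,8-tris(3-methylbut-2-en-1-yl)-2-[2,4,5-tris(methoxymethoxy)phenyl]-4H-chromen-4-one
Conditions: [RhCl(cod)]2 (2.5 mol %), 1,2,3,4-tetraphenylcyclopenta-1,3-diene (10 mol %), Cu(OAc)2·H2O (2.2 equiv), o-xylene, 130 °C, N2
Reagents that add atoms: none
Why: Rhodium-catalysed oxidative [4+2] annulation of a salicylaldehyde with an internal alkyne (aldehyde C–H activation), in which phenoxide-directed formyl C–H rhodation gives an acyl rhodacycle, the alkyne inserts with the acyl carbon bonding to the alkyl-bearing carbon and rhodium on the aryl-bearing carbon, and C–O reductive elimination closes the pyranone with the aryl group at C2 and the prenyl at C3 while Cu(II) reoxidises rhodium; the symmetric aldehyde makes both OH groups equivalent, the unused one becomes the 5-OH, and no stereocentre is formed.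

Step 7
Reactants: 11 5-hydroxy-7-methoxy-3,6,8-tris(3-methylbut-2-en-1-yl)-2-[2,4,5-tris(methoxymethoxy)phenyl]-4H-chromen-4-one
Product: 12 5-hydroxy-7-methoxy-3,6,8-tris(3-methylbut-2-en-1-yl)-2-(2,4,5-trihydroxyphenyl)-4H-chromen-4-one
Conditions: 3 M aq HCl–MeOH–THF (1:5:2), 40 °C, degassed, Ar
Reagents that add atoms: none
Why: Acid-catalysed acetal methanolysis (MOM deprotection) under mild, oxygen-free conditions kept below the threshold for acid cyclisation of the 5-OH onto the 6-prenyl group, with the aryl methyl ether, the chromone and the three trisubstituted alkenes stable to these conditions; no stereocentre is involved.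

## Compound list

1 | 2,4,6-trihydroxybenzaldehyde | O=Cc1c(O)cc(O)cc1O | starting material
2 | prenyl bromide (1-bromo-3-methylbut-2-ene) | CC(C)=CCBr | starting material
3 | 2,4,6-trihydroxy-3-(3-methylbut-2-en-1-yl)benzaldehyde (formed in step 1, not isolated) | O=Cc1c(O)cc(O)c(CC=C(C)C)c1O | intermediate
4 | 2,4,6-trihydroxy-3,5-bis(3-methylbut-2-en-1-yl)benzaldehyde | O=Cc1c(O)c(CC=C(C)C)c(O)c(CC=C(C)C)c1O | intermediate
5 | 2,6-dihydroxy-4-methoxy-3,5-bis(3-methylbut-2-en-1-yl)benzaldehyde | O=Cc1c(O)c(CC=C(C)C)c(OC)c(CC=C(C)C)c1O | intermediate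
6 | 2,4,5-trihydroxybenzaldehyde | O=Cc1cc(O)c(O)cc1O | starting material
7 | 2,4,5-tris(methoxymethoxy)benzaldehyde | O=Cc1cc(OCOC)c(OCOC)cc1OCOC | intermediate
8 | 1-(2-diazoethenyl)-2,4,5-tris(methoxymethoxy)benzene (diazoalkene formed in step 4, not isolated) | [N-]=[N+]=C=Cc1cc(OCOC)c(OCOC)cc1OCOC | intermediate
9 | 1-ethynyl-2,4,5-tris(methoxymethoxy)benzene | C#Cc1cc(OCOC)c(OCOC)cc1OCOC | intermediate
10 | 1,2,4-tris(methoxymethoxy)-5-(5-methylhex-4-en-1-yn-1-yl)benzene | CC(C)=CCC#Cc1cc(OCOC)c(OCOC)cc1OCOC | intermediate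
11 | 5-hydroxy-7-methoxy-3,6,8-tris(3-methylbut-2-en-1-yl)-2-[2,4,5-tris(methoxymethoxy)phenyl]-4H-chromen-4-one | COc1c(CC=C(C)C)c(O)c2c(=O)c(CC=C(C)C)c(-c3cc(OCOC)c(OCOC)cc3OCOC)oc2c1CC=C(C)C | intermediate
12 | 5-hydroxy-7-methoxy-3,6,8-tris(3-methylbut-2-en-1-yl)-2-(2,4,5-trihydroxyphenyl)-4H-chromen-4-one (CNP0330304.0, achiral) | COc1c(CC=C(C)C)c(O)c2c(=O)c(CC=C(C)C)c(-c3cc(O)c(O)cc3O)oc2c1CC=C(C)C | target

## Summary

Total step count: 7 (steps 1–2 make the A-ring aldehyde, steps 3–5 the alkyne, steps 6–7 join and unmask).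
Longest linear sequence: 5 steps (6 → 7 → 9 → 10 → 11 → 12).

## Three steps most likely to fail, with fallbacks

**Step 6 (key annulation).** The risks are isomerisation of the skipped enyne, wrong-way alkyne insertion giving the 3-aryl isomer, and Cu(II)-mediated oxidation of the prenylated phenol. The fallback drops C–H activation and builds C3–C4 by an aldol reaction. It sets out from 5 and 7 and comes back to the route at 12. Aldehyde 5 is capped (NaH, MOMCl, DMF) as 4-methoxy-2,6-bis(methoxymethoxy)-3,5-bis(3-methylbut-2-en-1-yl)benzaldehyde F1. Aldehyde 7 is treated with (4-methylpent-3-en-1-yl)magnesium bromide F2, made from commercial 5-bromo-2-methylpent-2-ene and Mg in THF, to give 5-methyl-1-[2,4,5-tris(methoxymethoxy)phenyl]hex-4-en-1-ol F3. Dess–Martin periodinane oxidises this to 5-methyl-1-[2,4,5-tris(methoxymethoxy)phenyl]hex-4-en-1-one F4. The lithium enolate of F4 (LDA, THF, −78 °C) adds to F1 to give the aldol 3-hydroxy-3-[4-methoxy-2,6-bis(methoxymethoxy)-3,5-bis(3-methylbut-2-en-1-yl)phenyl]-2-(3-methylbut-2-en-1-yl)-1-[2,4,5-tris(methoxymethoxy)phenyl]propan-1-one F5, a diastereomer mixture whose stereocentres are erased later. A second Dess–Martin oxidation gives 1-[4-methoxy-2,6-bis(methoxymethoxy)-3,5-bis(3-methylbut-2-en-1-yl)phenyl]-2-(3-methylbut-2-en-1-yl)-3-[2,4,5-tris(methoxymethoxy)phenyl]propane-1,3-dione F6. Treatment with 3 M HCl/MeOH at 50 °C removes all five MOM groups and cyclodehydrates to 12. Closure should go through an A-ring OH onto the B-ring carbonyl, because the A-ring carbonyl is di-ortho-substituted and chelated.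

**Step 1 (double C-prenylation).** The risks are low yield, O-alkylation and gem-dialkylation. The fallback replaces direct C-prenylation by Claisen rearrangement and olefin metathesis, and it also replaces step 2. It sets out from 1 and comes back at 5. Compound 1 is first methylated at the non-chelated 4-OH (MeI 1 equiv, K2CO3, DMF) to 2,6-dihydroxy-4-methoxybenzaldehyde F7. Both remaining phenols are allylated (allyl bromide, K2CO3, DMF, 60 °C) to give 2,6-bis(allyloxy)-4-methoxybenzaldehyde F8. A double aromatic Claisen rearrangement (N,N-diethylaniline, 190 °C), in which each allyloxy group has only one free ortho position, gives 3,5-diallyl-2,6-dihydroxy-4-methoxybenzaldehyde F9. Double cross-metathesis with excess 2-methylbut-2-ene (Grubbs II, CH2Cl2, 40 °C) converts both allyl groups into prenyl groups and delivers 5.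

**Step 7 (acidic global deprotection).** The risks are chroman formation from the 5-OH and 6-prenyl group, and air oxidation of the hydroxyhydroquinone ring. The fallback swaps the acid-labile MOM set for fluoride-labile silyl ethers. It sets out from 6 and comes back at 12. Compound 6 is silylated (TIPSCl, imidazole, DMF) to 2,4,5-tris(triisopropylsilyloxy)benzaldehyde F10. Colvin homologation with lithiated trimethylsilyldiazomethane (THF, −78 °C → rt, no methanolic base) gives 1-ethynyl-2,4,5-tris(triisopropylsilyloxy)benzene F11. Copper-catalysed coupling with 2 as in step 5 gives 1,2,4-tris(triisopropylsilyloxy)-5-(5-methylhex-4-en-1-yn-1-yl)benzene F12. Annulation with 5 under the step 6 conditions gives 5-hydroxy-7-methoxy-3,6,8-tris(3-methylbut-2-en-1-yl)-2-[2,4,5-tris(triisopropylsilyloxy)phenyl]-4H-chromen-4-one F13. Buffered fluoride (TBAF/AcOH, THF, 0 °C, Ar) then gives 12 without any acid contact.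

## Further compounds

F1 | step 6 | 4-methoxy-2,6-bis(methoxymethoxy)-3,5-bis(3-methylbut-2-en-1-yl)benzaldehyde | COc1c(CC=C(C)C)c(OCOC)c(C=O)c(OCOC)c1CC=C(C)C
F2 | step 6 | (4-methylpent-3-en-1-yl)magnesium bromide | CC(C)=CCC[Mg]Br
F3 | step 6 | 5-methyl-1-[2,4,5-tris(methoxymethoxy)phenyl]hex-4-en-1-ol (racemic) | CC(C)=CCCC(O)c1cc(OCOC)c(OCOC)cc1OCOC
F4 | step 6 | 5-methyl-1-[2,4,5-tris(methoxymethoxy)phenyl]hex-4-en-1-one | CC(C)=CCCC(=O)c1cc(OCOC)c(OCOC)cc1OCOC
F5 | step 6 | 3-hydroxy-3-[4-methoxy-2,6-bis(methoxymethoxy)-3,5-bis(3-methylbut-2-en-1-yl)phenyl]-2-(3-methylbut-2-en-1-yl)-1-[2,4,5-tris(methoxymethoxy)phenyl]propan-1-one (diastereomer mixture) | COc1c(CC=C(C)C)c(OCOC)c(C(O)C(CC=C(C)C)C(=O)c2cc(OCOC)c(OCOC)cc2OCOC)c(OCOC)c1CC=C(C)C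
F6 | step 6 | 1-[4-methoxy-2,6-bis(methoxymethoxy)-3,5-bis(3-methylbut-2-en-1-yl)phenyl]-2-(3-methylbut-2-en-1-yl)-3-[2,4,5-tris(methoxymethoxy)phenyl]propane-1,3-dione (racemic) | COc1c(CC=C(C)C)c(OCOC)c(C(=O)C(CC=C(C)C)C(=O)c2cc(OCOC)c(OCOC)cc2OCOC)c(OCOC)c1CC=C(C)C
F7 | step 1 | 2,6-dihydroxy-4-methoxybenzaldehyde | COc1cc(O)c(C=O)c(O)c1
F8 | step 1 | 2,6-bis(allyloxy)-4-methoxybenzaldehyde | COc1cc(OCC=C)c(C=O)c(OCC=C)c1
F9 | step 1 | 3,5-diallyl-2,6-dihydroxy-4-methoxybenzaldehyde | COc1c(CC=C)c(O)c(C=O)c(O)c1CC=C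
F10 | step 7 | 2,4,5-tris(triisopropylsilyloxy)benzaldehyde | O=Cc1cc(O[Si](C(C)C)(C(C)C)C(C)C)c(O[Si](C(C)C)(C(C)C)C(C)C)cc1O[Si](C(C)C)(C(C)C)C(C)C
F11 | step 7 | 1-ethynyl-2,4,5-tris(triisopropylsilyloxy)benzene | C#Cc1cc(O[Si](C(C)C)(C(C)C)C(C)C)c(O[Si](C(C)C)(C(C)C)C(C)C)cc1O[Si](C(C)C)(C(C)C)C(C)C
F12 | step 7 | 1,2,4-tris(triisopropylsilyloxy)-5-(5-methylhex-4-en-1-yn-1-yl)benzene | CC(C)=CCC#Cc1cc(O[Si](C(C)C)(C(C)C)C(C)C)c(O[Si](C(C)C)(C(C)C)C(C)C)cc1O[Si](C(C)C)(C(C)C)C(C)C
F13 | step 7 | 5-hydroxy-7-methoxy-3,6,8-tris(3-methylbut-2-en-1-yl)-2-[2,4,5-tris(triisopropylsilyloxy)phenyl]-4H-chromen-4-one | COc1c(CC=C(C)C)c(O)c2c(=O)c(CC=C(C)C)c(-c3cc(O[Si](C(C)C)(C(C)C)C(C)C)c(O[Si](C(C)C)(C(C)C)C(C)C)cc3O[Si](C(C)C)(C(C)C)C(C)C)oc2c1CC=C(C)C
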